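**Retrosynthetic overview**
- The chroman O1–C2 bond is cut last (intramolecular Mitsunobu), giving an open-chain (R)-2,3-diarylpropan-1-ol.
- The C3–C4 bond is the late fragment union: Evans benzylation of a B-ring arylacetyl imide (chromene already in place) with an A-ring benzyl bromide; the auxiliary sets C3.
- A fragment: resorcinol → 3,5-dimethoxyphenol (C–H borylation/oxidation) → para-formylation, O-tosylation, chelation-controlled mono-demethylation, O-allylation, CH2Br.
- B fragment: resorcinol → 2,4-dihydroxybenzaldehyde → 4-OTs → tertiary propargyl ether → Claisen/6π closure of the dimethylpyran → CHO to CH2CO2H → imide.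
- Ring order: chromene pyran ring (B fragment, before coupling), then the chroman pyran ring (after coupling), then detosylation.

Assumption: the recoverable chiral auxiliary (R)-4-benzyl-2-oxazolidinone is classed as a reagent, like the tosyl and allyl groups, because none of its atoms reach the target; only compounds that supply skeleton atoms are numbered as starting materials.

**A fragment**

Step 1
Reactants: 1 resorcinol
Product: 2 1,3-dimethoxybenzene
Conditions: MeI (2.5 equiv), K2CO3, acetone, reflux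
Reagents that add atoms: iodomethane CI
Why: Williamson O-methylation of both phenols.

Step 2
Reactants: 2 1,3-dimethoxybenzene
Product: 4 3,5-dimethoxyphenol, via arylboronate 3 (not isolated)
Conditions: [Ir(OMe)(cod)]2 (1 mol%), dtbpy (2 mol%), HBpin, THF, 80 °C; then Oxone, acetone/H2O, 0 °C → rt
Reagents that add atoms: pinacolborane CC1(C)OBOC1(C)C (into 3 only); Oxone (KHSO5) [K+].[O-]S(=O)(=O)OO
Why: Sterically controlled Ir-catalysed C–H borylation reaches only C5, the one C–H with no ortho substituent, and peroxide oxidation of the C–B bond gives the phenol in one pot.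

Step 3
Reactants: 4 3,5-dimethoxyphenol
Product: 5 4-hydroxy-2,6-dimethoxybenzaldehyde
Conditions: POCl3, DMF, 0 °C → rt; aq. NaOAc, 50 °C; crystallise away from the minor 2-formyl isomer
Reagents that add atoms: N,N-dimethylformamide CN(C)C=O; water O
Why: Vilsmeier–Haack formylation, directed mainly para to the free OH (the carbon between the two OMe groups).

Step 4
Reactants: 5 4-hydroxy-2,6-dimethoxybenzaldehyde
Product: 6 4-formyl-3,5-dimethoxyphenyl 4-methylbenzenesulfonate
Conditions: TsCl, Et3N, DMAP (cat.), CH2Cl2, 0 °C → rt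
Reagents that add atoms: p-toluenesulfonyl chloride Cc1ccc(cc1)S(Cl)(=O)=O
Why: O-sulfonylation; the tosylate protects this phenol and is electron-withdrawing enough to make the later 2,6-dialkoxybenzyl bromide handleable.

Step 5
Reactants: 6 4-formyl-3,5-dimethoxyphenyl 4-methylbenzenesulfonate
Product: 7 4-formyl-3-hydroxy-5-methoxyphenyl 4-methylbenzenesulfonate
Conditions: BCl3 (1.2 equiv), CH2Cl2, −78 → 0 °C; H2O
Reagents that add atoms: none
Why: Chelation-controlled Lewis-acid demethylation ortho to the carbonyl; the two OMe groups are equivalent and the boron chelate stops the reaction after one cleavage.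

Step 6
Reactants: 7 4-formyl-3-hydroxy-5-methoxyphenyl 4-methylbenzenesulfonate
Product: 8 3-(allyloxy)-4-formyl-5-methoxyphenyl 4-methylbenzenesulfonate
Conditions: allyl bromide, K2CO3, DMF, rt
Reagents that add atoms: allyl bromide C=CCBr
Why: Williamson etherification installs an ortho-O protecting group removable by Pd(0) without touching tosylates or the chromene.

Step 7
Reactants: 8 3-(allyloxy)-4-formyl-5-methoxyphenyl 4-methylbenzenesulfonate
Product: 9 3-(allyloxy)-4-(hydroxymethyl)-5-methoxyphenyl 4-methylbenzenesulfonate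
Conditions: NaBH4, THF/MeOH, 0 °C
Reagents that add atoms: none
Why: Chemoselective borohydride reduction of the aldehyde.

Step 8
Reactants: 9 3-(allyloxy)-4-(hydroxymethyl)-5-methoxyphenyl 4-methylbenzenesulfonate
Product: 10 3-(allyloxy)-4-(bromomethyl)-5-methoxyphenyl 4-methylbenzenesulfonate
Conditions: PBr3 (0.4 equiv), Et2O, 0 °C; used at once
Reagents that add atoms: phosphorus tribromide BrP(Br)Br
Why: Benzylic alcohol-to-bromide substitution through the phosphite ester.

**B fragment**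

Step 9
Reactants: 1 resorcinol
Product: 11 2,4-dihydroxybenzaldehyde
Conditions: POCl3, DMF, MeCN, −15 °C → rt; then H2O, 50 °C
Reagents that add atoms: N,N-dimethylformamide CN(C)C=O; water O
Why: Vilsmeier–Haack formylation at C4 of resorcinol (ortho/para to the two OH groups).

Step 10
Reactants: 11 2,4-dihydroxybenzaldehyde
Product: 12 4-formyl-3-hydroxyphenyl 4-methylbenzenesulfonate
Conditions: TsCl (1.0 equiv), K2CO3, acetone, rt
Reagents that add atoms: p-toluenesulfonyl chloride Cc1ccc(cc1)S(Cl)(=O)=O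
Why: Selective sulfonylation of the para-OH, because the ortho-OH is held in a hydrogen bond to the aldehyde.

Step 11
Reactants: 12 4-formyl-3-hydroxyphenyl 4-methylbenzenesulfonate; 13 3-chloro-3-methylbut-1-yne
Product: 14 4-formyl-3-[(2-methylbut-3-yn-2-yl)oxy]phenyl 4-methylbenzenesulfonate
Conditions: DBU, CuCl2·2H2O (0.5 mol%), MeCN, 0 °C → rt
Reagents that add atoms: none
Why: Cu-catalysed propargylic etherification via a copper allenylidene makes the tertiary aryl propargyl ether that plain SN2 cannot.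

Step 12
Reactants: 14 4-formyl-3-[(2-methylbut-3-yn-2-yl)oxy]phenyl 4-methylbenzenesulfonate
Product: 15 8-formyl-2,2-dimethyl-2H-chromen-5-yl 4-methylbenzenesulfonate
Conditions: o-dichlorobenzene, 180 °C
Reagents that add atoms: none
Why: Aromatic propargyl Claisen rearrangement to the only free ortho carbon, then 1,5-H shift and oxa-6π electrocyclisation close the 2,2-dimethyl-2H-pyran with the ring O next to the formyl-bearing carbon.

Step 13
Reactants: 15 8-formyl-2,2-dimethyl-2H-chromen-5-yl 4-methylbenzenesulfonate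
Product: 17 2,2-dimethyl-8-(2-oxoethyl)-2H-chromen-5-yl 4-methylbenzenesulfonate, via enol ether 16 (not isolated)
Conditions: Ph3P(CH2OMe)Cl, KHMDS, THF, 0 °C → rt; then 2 M HCl, THF, 40 °C; crude aldehyde used directly
Reagents that add atoms: (methoxymethyl)triphenylphosphonium chloride COC[P+](c1ccccc1)(c1ccccc1)c1ccccc1.[Cl-]; water O
Why: Wittig methoxymethylenation followed by enol ether hydrolysis is a one-carbon homologation of the aldehyde.

Step 14
Reactants: 17 2,2-dimethyl-8-(2-oxoethyl)-2H-chromen-5-yl 4-methylbenzenesulfonate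
Product: 18 [2,2-dimethyl-5-(tosyloxy)-2H-chromen-8-yl]acetic acid
Conditions: NaClO2, NaH2PO4, 2-methyl-2-butene, t-BuOH/H2O, 0 °C → rt
Reagents that add atoms: sodium chlorite [Na+].[O-]Cl=O
Why: Pinnick oxidation; the alkene scavenger removes HOCl so the chromene double bond is untouched.

Step 15
Reactants: 18 [2,2-dimethyl-5-(tosyloxy)-2H-chromen-8-yl]acetic acid
Product: 20 (R)-4-benzyl-3-{[2,2-dimethyl-5-(tosyloxy)-2H-chromen-8-yl]acetyl}oxazolidin-2-one, via mixed pivalic anhydride 19 (not isolated)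
Conditions: PivCl, Et3N, THF, −20 °C; then (R)-4-benzyl-2-oxazolidinone, LiCl, −20 °C → rt
Reagents that add atoms: pivaloyl chloride CC(C)(C)C(Cl)=O (into 19 only); (R)-4-benzyl-2-oxazolidinone O=C1N[C@H](Cc2ccccc2)CO1
Why: Mixed-anhydride N-acylation of the oxazolidinone at the less hindered carbonyl.

**Coupling and endgame**

Step 16
Reactants: 20 (R)-4-benzyl-3-{[2,2-dimethyl-5-(tosyloxy)-2H-chromen-8-yl]acetyl}oxazolidin-2-one; 10 3-(allyloxy)-4-(bromomethyl)-5-methoxyphenyl 4-methylbenzenesulfonate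
Product: 22 (R)-4-benzyl-3-{(2R)-3-[2-(allyloxy)-6-methoxy-4-(tosyloxy)phenyl]-2-[2,2-dimethyl-5-(tosyloxy)-2H-chromen-8-yl]propanoyl}oxazolidin-2-one, via sodium Z-enolate 21 (not isolated)
Conditions: NaHMDS (1.05 equiv), THF, −78 °C; then 10 (1.3 equiv), −78 → −45 °C; minor diastereomer removed by chromatography
Reagents that add atoms: sodium bis(trimethylsilyl)amide C[Si](C)(C)[N-][Si](C)(C)C.[Na+] (into 21 only)
Why: Evans asymmetric alkylation: the benzyl group of the (R)-auxiliary shields one face of the chelated Z-enolate, so the benzyl bromide enters from the other face and sets the future C3 as R.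

Step 17
Reactants: 22 (R)-4-benzyl-3-{(2R)-3-[2-(allyloxy)-6-methoxy-4-(tosyloxy)phenyl]-2-[2,2-dimethyl-5-(tosyloxy)-2H-chromen-8-yl]propanoyl}oxazolidin-2-one
Product: 23 3-(allyloxy)-4-{(2R)-2-[2,2-dimethyl-5-(tosyloxy)-2H-chromen-8-yl]-3-hydroxypropyl}-5-methoxyphenyl 4-methylbenzenesulfonate
Conditions: LiBH4, MeOH (1 equiv), THF, 0 °C
Reagents that add atoms: none
Why: Reductive cleavage of the imide at the exocyclic carbonyl gives the primary alcohol without epimerising the α-aryl centre, after which the stereocentre is no longer next to a carbonyl.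

Step 18
Reactants: 23 3-(allyloxy)-4-{(2R)-2-[2,2-dimethyl-5-(tosyloxy)-2H-chromen-8-yl]-3-hydroxypropyl}-5-methoxyphenyl 4-methylbenzenesulfonate
Product: 24 4-{(2R)-2-[2,2-dimethyl-5-(tosyloxy)-2H-chromen-8-yl]-3-hydroxypropyl}-3-hydroxy-5-methoxyphenyl 4-methylbenzenesulfonate
Conditions: Pd(PPh3)4 (5 mol%), morpholine, THF, rt
Reagents that add atoms: none
Why: Tsuji–Trost deallylation frees only the ortho phenol; aryl tosylates and the chromene are inert to Pd(0) at rt.

Step 19
Reactants: 24 4-{(2R)-2-[2,2-dimethyl-5-(tosyloxy)-2H-chromen-8-yl]-3-hydroxypropyl}-3-hydroxy-5-methoxyphenyl 4-methylbenzenesulfonate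
Product: 25 (3R)-3-[2,2-dimethyl-5-(tosyloxy)-2H-chromen-8-yl]-5-methoxychroman-7-yl 4-methylbenzenesulfonate
Conditions: PPh3, DIAD, THF (0.02 M), 0 °C → rt
Reagents that add atoms: none
Why: Intramolecular Mitsunobu etherification (6-exo-tet) at the primary carbon closes the chroman ring and leaves C3 untouched.

Step 20
Reactants: 25 (3R)-3-[2,2-dimethyl-5-(tosyloxy)-2H-chromen-8-yl]-5-methoxychroman-7-yl 4-methylbenzenesulfonate
Product: 26 (3R)-3-(5-hydroxy-2,2-dimethyl-2H-chromen-8-yl)-5-methoxychroman-7-ol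
Conditions: 2 M aq. NaOH, 1,4-dioxane, 80 °C, Ar; then 1 M HCl to pH 5
Reagents that add atoms: none
Why: Sulfonate ester hydrolysis by hydroxide attack at sulfur frees both phenols; no acid, hydrogen or alcohol co-solvent is present, so the chromene alkene, the methyl ether and C3 are unaffected.

**Compound list**
1 | resorcinol | Oc1cccc(O)c1 | starting material
2 | 1,3-dimethoxybenzene | COc1cccc(OC)c1 | intermediate
3 | 2-(3,5-dimethoxyphenyl)-4,4,5,5-tetramethyl-1,3,2-dioxaborolane (arylboronate) | COc1cc(OC)cc(c1)B1OC(C)(C)C(C)(C)O1 | intermediate (not isolated)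
4 | 3,5-dimethoxyphenol | COc1cc(O)cc(OC)c1 | intermediate
5 | 4-hydroxy-2,6-dimethoxybenzaldehyde | COc1cc(O)cc(OC)c1C=O | intermediate
6 | 4-formyl-3,5-dimethoxyphenyl 4-methylbenzenesulfonate | COc1cc(OS(=O)(=O)c2ccc(C)cc2)cc(OC)c1C=O | intermediate
7 | 4-formyl-3-hydroxy-5-methoxyphenyl 4-methylbenzenesulfonate | COc1cc(OS(=O)(=O)c2ccc(C)cc2)cc(O)c1C=O | intermediate
8 | 3-(allyloxy)-4-formyl-5-methoxyphenyl 4-methylbenzenesulfonate | COc1cc(OS(=O)(=O)c2ccc(C)cc2)cc(OCC=C)c1C=O | intermediate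
9 | 3-(allyloxy)-4-(hydroxymethyl)-5-methoxyphenyl 4-methylbenzenesulfonate | COc1cc(OS(=O)(=O)c2ccc(C)cc2)cc(OCC=C)c1CO | intermediate
10 | 3-(allyloxy)-4-(bromomethyl)-5-methoxyphenyl 4-methylbenzenesulfonate | COc1cc(OS(=O)(=O)c2ccc(C)cc2)cc(OCC=C)c1CBr | intermediate
11 | 2,4-dihydroxybenzaldehyde | O=Cc1ccc(O)cc1O | intermediate
12 | 4-formyl-3-hydroxyphenyl 4-methylbenzenesulfonate | O=Cc1ccc(OS(=O)(=O)c2ccc(C)cc2)cc1O | intermediate
13 | 3-chloro-3-methylbut-1-yne | CC(C)(Cl)C#C | starting material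
14 | 4-formyl-3-[(2-methylbut-3-yn-2-yl)oxy]phenyl 4-methylbenzenesulfonate | O=Cc1ccc(OS(=O)(=O)c2ccc(C)cc2)cc1OC(C)(C)C#C | intermediate
15 | 8-formyl-2,2-dimethyl-2H-chromen-5-yl 4-methylbenzenesulfonate | O=Cc1ccc(OS(=O)(=O)c2ccc(C)cc2)c2C=CC(C)(C)Oc12 | intermediate
16 | 8-(2-methoxyvinyl)-2,2-dimethyl-2H-chromen-5-yl 4-methylbenzenesulfonate (E/Z mixture) | COC=Cc1ccc(OS(=O)(=O)c2ccc(C)cc2)c2C=CC(C)(C)Oc12 | intermediate (not isolated)
17 | 2,2-dimethyl-8-(2-oxoethyl)-2H-chromen-5-yl 4-methylbenzenesulfonate | O=CCc1ccc(OS(=O)(=O)c2ccc(C)cc2)c2C=CC(C)(C)Oc12 | intermediate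
18 | [2,2-dimethyl-5-(tosyloxy)-2H-chromen-8-yl]acetic acid | OC(=O)Cc1ccc(OS(=O)(=O)c2ccc(C)cc2)c2C=CC(C)(C)Oc12 | intermediate
19 | [2,2-dimethyl-5-(tosyloxy)-2H-chromen-8-yl]acetic pivalic anhydride | CC(C)(C)C(=O)OC(=O)Cc1ccc(OS(=O)(=O)c2ccc(C)cc2)c2C=CC(C)(C)Oc12 | intermediate (not isolated)
20 | (R)-4-benzyl-3-{[2,2-dimethyl-5-(tosyloxy)-2H-chromen-8-yl]acetyl}oxazolidin-2-one | O=C(Cc1ccc(OS(=O)(=O)c2ccc(C)cc2)c2C=CC(C)(C)Oc12)N1[C@H](Cc2ccccc2)COC1=O | intermediate
21 | sodium (Z)-enolate of 20 | [Na+].[O-]/C(=C\c1ccc(OS(=O)(=O)c2ccc(C)cc2)c2C=CC(C)(C)Oc12)N1[C@H](Cc2ccccc2)COC1=O | intermediate (not isolated)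
22 | (R)-4-benzyl-3-{(2R)-3-[2-(allyloxy)-6-methoxy-4-(tosyloxy)phenyl]-2-[2,2-dimethyl-5-(tosyloxy)-2H-chromen-8-yl]propanoyl}oxazolidin-2-one | COc1cc(OS(=O)(=O)c2ccc(C)cc2)cc(OCC=C)c1C[C@H](c1ccc(OS(=O)(=O)c2ccc(C)cc2)c2C=CC(C)(C)Oc12)C(=O)N1[C@H](Cc2ccccc2)COC1=O | intermediate
23 | 3-(allyloxy)-4-{(2R)-2-[2,2-dimethyl-5-(tosyloxy)-2H-chromen-8-yl]-3-hydroxypropyl}-5-methoxyphenyl 4-methylbenzenesulfonate | COc1cc(OS(=O)(=O)c2ccc(C)cc2)cc(OCC=C)c1C[C@H](c1ccc(OS(=O)(=O)c2ccc(C)cc2)c2C=CC(C)(C)Oc12)CO | intermediate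
24 | 4-{(2R)-2-[2,2-dimethyl-5-(tosyloxy)-2H-chromen-8-yl]-3-hydroxypropyl}-3-hydroxy-5-methoxyphenyl 4-methylbenzenesulfonate | COc1cc(OS(=O)(=O)c2ccc(C)cc2)cc(O)c1C[C@H](c1ccc(OS(=O)(=O)c2ccc(C)cc2)c2C=CC(C)(C)Oc12)CO | intermediate
25 | (3R)-3-[2,2-dimethyl-5-(tosyloxy)-2H-chromen-8-yl]-5-methoxychroman-7-yl 4-methylbenzenesulfonate | COc1cc(OS(=O)(=O)c2ccc(C)cc2)cc2c1C[C@H](c1ccc(OS(=O)(=O)c3ccc(C)cc3)c3C=CC(C)(C)Oc13)CO2 | intermediate
26 | (3R)-3-(5-hydroxy-2,2-dimethyl-2H-chromen-8-yl)-5-methoxychroman-7-ol | COc1cc(O)cc2c1C[C@H](c1ccc(O)c3c1OC(C)(C)C=C3)CO2 | target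

**Totals**
Total step count: 20. Longest linear sequence: 13 (steps 1–8, then 16–20); the other branch is 12 (steps 9–15, then 16–20).

**Three steps most likely to fail**

Step 16 (hindered Evans benzylation; the enolate can fragment to a ketene if the alkylation is slow). The fallback sets out from acid 18, together with bromide 10, and comes back at alcohol 23. The auxiliary is dropped. Acid 18 is converted into its dilithium enediolate with a C2-symmetric Koga-type chiral tetramine dilithium amide (n-BuLi, THF, −78 °C), using the enantiomer of the base that delivers the R acid. Direct alkylation with 10 gives (2R)-3-[2-(allyloxy)-6-methoxy-4-(tosyloxy)phenyl]-2-[2,2-dimethyl-5-(tosyloxy)-2H-chromen-8-yl]propanoic acid F1. The enediolate is more nucleophilic than the imide enolate and cannot collapse to a ketene. Ethyl chloroformate and N-methylmorpholine (THF, −15 °C) then give the mixed ethyl carbonic anhydride F2, which NaBH4 (THF/H2O, 0 °C) reduces to 23.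

Step 13 (acidic enol ether hydrolysis next to the chromene, and a fragile arylacetaldehyde). The fallback sets out from aldehyde 15 and comes back at acid 18 by an Arndt–Eistert homologation, which avoids both aqueous acid and the aldehyde 17. Pinnick oxidation of 15 gives 2,2-dimethyl-5-(tosyloxy)-2H-chromene-8-carboxylic acid F3. Oxalyl chloride with catalytic DMF gives 2,2-dimethyl-5-(tosyloxy)-2H-chromene-8-carbonyl chloride F4. TMSCHN2 and Et3N (THF/MeCN, 0 °C) give 8-(2-diazoacetyl)-2,2-dimethyl-2H-chromen-5-yl 4-methylbenzenesulfonate F5. Wolff rearrangement (AgOBz cat., Et3N, THF/H2O, rt) gives 18.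

Step 3 (para/ortho mixture in the Vilsmeier formylation, modest isolated yield). The fallback sets out from phenol 4 and comes back at aldehyde 5, replacing electrophilic substitution with directed ortho-metalation. TIPSCl and imidazole give (3,5-dimethoxyphenoxy)triisopropylsilane F6. n-BuLi/TMEDA (THF, 0 °C) lithiates only the carbon between the two methoxy groups, because the bulky silyl ether does not direct, giving [2,6-dimethoxy-4-(triisopropylsilyloxy)phenyl]lithium F7. A DMF quench gives 2,6-dimethoxy-4-[(triisopropylsilyl)oxy]benzaldehyde F8, and TBAF (THF, 0 °C) gives 5.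

**Further compounds**
F1 | step 16 | (2R)-3-[2-(allyloxy)-6-methoxy-4-(tosyloxy)phenyl]-2-[2,2-dimethyl-5-(tosyloxy)-2H-chromen-8-yl]propanoic acid | COc1cc(OS(=O)(=O)c2ccc(C)cc2)cc(OCC=C)c1C[C@H](c1ccc(OS(=O)(=O)c2ccc(C)cc2)c2C=CC(C)(C)Oc12)C(O)=O
F2 | step 16 | mixed ethyl carbonic anhydride of F1 | COc1cc(OS(=O)(=O)c2ccc(C)cc2)cc(OCC=C)c1C[C@H](c1ccc(OS(=O)(=O)c2ccc(C)cc2)c2C=CC(C)(C)Oc12)C(=O)OC(=O)OCC
F3 | step 13 | 2,2-dimethyl-5-(tosyloxy)-2H-chromene-8-carboxylic acid | OC(=O)c1ccc(OS(=O)(=O)c2ccc(C)cc2)c2C=CC(C)(C)Oc12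
F4 | step 13 | 2,2-dimethyl-5-(tosyloxy)-2H-chromene-8-carbonyl chloride | ClC(=O)c1ccc(OS(=O)(=O)c2ccc(C)cc2)c2C=CC(C)(C)Oc12
F5 | step 13 | 8-(2-diazoacetyl)-2,2-dimethyl-2H-chromen-5-yl 4-methylbenzenesulfonate | [N-]=[N+]=CC(=O)c1ccc(OS(=O)(=O)c2ccc(C)cc2)c2C=CC(C)(C)Oc12
F6 | step 3 | (3,5-dimethoxyphenoxy)triisopropylsilane | COc1cc(OC)cc(O[Si](C(C)C)(C(C)C)C(C)C)c1
F7 | step 3 | [2,6-dimethoxy-4-(triisopropylsilyloxy)phenyl]lithium | [Li]c1c(OC)cc(O[Si](C(C)C)(C(C)C)C(C)C)cc1OC
F8 | step 3 | 2,6-dimethoxy-4-[(triisopropylsilyl)oxy]benzaldehyde | COc1cc(O[Si](C(C)C)(C(C)C)C(C)C)cc(OC)c1C=O
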